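Labdane numbering is used. The plan rests on opening ring B at C5–C6. C5, the ring-fusion carbon between the quaternary C4 and C10, and C8, which carries the exocyclic methylene, are 1,4-related in ring B; with both as carbonyls, C5 and the enone β-carbon C6 are two electrophilic carbons that SmI2 unites by polarity reversal. The precursor is a monocyclic ring A ketone (non-enolisable C5=O, made from ketoisophorone) whose quaternary C10 carries the chain C9–C8(=O)–C7=C6, with the C11–C16 side chain on C9. One operation closes ring B and leaves C8=O for methylenation; dehydration and hydrogenation then turn the C5 carbinol into the trans ring fusion.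

Key step: step 9

Remark: (S)-methyl hydrogen 3-methylglutarate (6) is taken as a purchasable, enantiopure half-ester; C9 is carried as an epimer mixture from step 7 and fixed by equilibration in step 11.

Step 1
Reactants: 1 ketoisophorone (2,6,6-trimethylcyclohex-2-ene-1,4-dione)
Product: 2 (R)-4-hydroxy-2,6,6-trimethylcyclohex-2-en-1-one
Conditions: RuCl[(R,R)-TsDPEN](p-cymene) (1 mol%), i-PrOH, rt
Reagents that add atoms: none
Why: Noyori-type asymmetric transfer hydrogenation should reduce only the less hindered carbonyl (the future C2; the future C5 carbonyl is shielded by the gem-dimethyl carbon and the methyl-bearing alkene carbon), and the (R,R)-ligand is expected, by the aryl/alkenyl ketone model, to give the R carbinol that becomes the 2β-oxygen.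

Step 2
Reactants: 2 (R)-4-hydroxy-2,6,6-trimethylcyclohex-2-en-1-one
Product: 3 (R)-4-(benzyloxy)-2,6,6-trimethylcyclohex-2-en-1-one
Conditions: BnOC(=NH)CCl3, TfOH (cat.), CH2Cl2/cyclohexane, 0 °C to rt
Reagents that add atoms: benzyl 2,2,2-trichloroacetimidate (N=C(OCc1ccccc1)C(Cl)(Cl)Cl)
Why: acid-catalysed O-benzylation with the trichloroacetimidate protects the carbinol without base, so the enone and the stereocentre are untouched.

Step 3
Reactants: 3 (R)-4-(benzyloxy)-2,6,6-trimethylcyclohex-2-en-1-one
Product: 5 2-[(1R,5R)-5-(benzyloxy)-1,3,3-trimethyl-2-oxocyclohexyl]-N-methoxy-N-methylacetamide, via lithium enolate 4 (not isolated)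
Conditions: LiBH(s-Bu)3, THF, −78 °C; then BrCH2C(O)N(OMe)Me, DMPU, −78 to 0 °C
Reagents that add atoms: 2-bromo-N-methoxy-N-methylacetamide (BrCC(=O)N(C)OC)
Why: reductive alkylation: the trialkylborohydride adds hydride 1,4 to the β-unsubstituted enone (as with carvone) and gives regiospecifically the tetrasubstituted C10 enolate, which the α-bromo amide should alkylate by axial attack on the half-chair with equatorial OBn, anti to the benzyloxy group, so that the C10 quaternary centre forms with methyl cis to the C2 oxygen.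

Step 4
Reactants: 6 (S)-5-methoxy-3-methyl-5-oxopentanoic acid
Product: 7 1-tert-butyl 5-methyl (R)-3-methylpentanedioate
Conditions: t-BuOC(=NH)CCl3, BF3·OEt2 (cat.), CH2Cl2/cyclohexane, rt
Reagents that add atoms: tert-butyl 2,2,2-trichloroacetimidate (N=C(OC(C)(C)C)C(Cl)(Cl)Cl)
Why: acid-catalysed tert-butylation of the free carboxylic acid leaves the methyl ester and the stereocentre untouched (the descriptor changes only by priority).

Step 5
Reactants: 7 1-tert-butyl 5-methyl (R)-3-methylpentanedioate
Product: 8 tert-butyl (R)-5-hydroxy-3-methylpentanoate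
Conditions: LiBH4, THF, 0 °C to rt
Reagents that add atoms: none
Why: chemoselective ester reduction: LiBH4 reduces the methyl ester but not the hindered tert-butyl ester.

Step 6
Reactants: 8 tert-butyl (R)-5-hydroxy-3-methylpentanoate
Product: 9 tert-butyl (S)-5-iodo-3-methylpentanoate
Conditions: I2, PPh3, imidazole, CH2Cl2, 0 °C
Reagents that add atoms: iodine (II)
Why: Appel-type iodination (Garegg–Samuelsson conditions) of the primary alcohol, remote from the stereocentre (the descriptor changes only by priority).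

Step 7
Reactants: 5 2-[(1R,5R)-5-(benzyloxy)-1,3,3-trimethyl-2-oxocyclohexyl]-N-methoxy-N-methylacetamide; 9 tert-butyl (S)-5-iodo-3-methylpentanoate
Product: 11 tert-butyl (3R)-6-[(1R,5R)-5-(benzyloxy)-1,3,3-trimethyl-2-oxocyclohexyl]-7-[methoxy(methyl)amino]-3-methyl-7-oxoheptanoate (both C9 epimers), via lithium amide enolate 10 (not isolated)
Conditions: LDA, THF, −78 °C; then 9, DMPU, −78 to −20 °C
Reagents that add atoms: none
Why: amide enolate alkylation with a primary iodide; LDA can only deprotonate C9 because the C5 ketone has no α-hydrogen, and the C9 epimer mixture is corrected in step 11.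

Step 8
Reactants: 11 tert-butyl (3R)-6-[(1R,5R)-5-(benzyloxy)-1,3,3-trimethyl-2-oxocyclohexyl]-7-[methoxy(methyl)amino]-3-methyl-7-oxoheptanoate
Product: 13 tert-butyl (3R)-6-[(1R,5R)-5-(benzyloxy)-1,3,3-trimethyl-2-oxocyclohexyl]-3-methyl-7-oxonon-8-enoate (both C9 epimers), via magnesium hemiaminal chelate 12 (not isolated)
Conditions: CH2=CHMgBr, THF, −20 to 0 °C; inverse quench into cold aq. NH4Cl
Reagents that add atoms: vinylmagnesium bromide (C=C[Mg]Br)
Why: Weinreb ketone synthesis: the chelated tetrahedral adduct prevents over-addition, the hindered C5 ketone and the tert-butyl ester should not react at this temperature, and the inverse quench keeps the liberated amine from adding to the enone.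

Step 9
Reactants: 13 tert-butyl (3R)-6-[(1R,5R)-5-(benzyloxy)-1,3,3-trimethyl-2-oxocyclohexyl]-3-methyl-7-oxonon-8-enoate
Product: 15 tert-butyl 2β-(benzyloxy)-5-hydroxy-8-oxo-17-norlabdan-15-oate (epimers at C5 and C9), via samarium alkoxide enolate 14 (not isolated)
Conditions: SmI2 (2.5 equiv), HMPA, THF, −78 to 0 °C, high dilution; aq. NH4Cl
Reagents that add atoms: none
Why: SmI2 transfers an electron to the vinyl ketone, the more easily reduced carbonyl, to give a samarium-bound allyl-type radical anion with spin at C6; this carbon (as the radical or, after a second electron, as a β-samario ketone, that is a homoenolate) adds to the samarium-activated C5 carbonyl, so two electrophilic carbons are joined by polarity reversal. The closest known reaction type is the SmI2-mediated intramolecular ketyl–olefin (carbonyl–activated alkene) reductive coupling, and the alternative ketyl-first pathway leads to the same bond. Ring B closes in the 6-endo-trig mode with respect to the C6=C7 bond (exo with respect to C5=O), through a cyclohexene-like transition state that contains the C7=C8 enolate. The new stereocentre C5 (tertiary carbinol) need not be controlled because step 10 removes it, and C9 stays a mixture that step 11 corrects. The step needs cross-coupling in preference to enone hydrodimerisation and to plain 1,4-reduction; high dilution, the absence of a proton source and the non-enolisable, pinacol-resistant C5 ketone between C4 and C10 should secure this.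

Step 10
Reactants: 15 tert-butyl 2β-(benzyloxy)-5-hydroxy-8-oxo-17-norlabdan-15-oate
Product: 16 tert-butyl 2β-(benzyloxy)-8-oxo-17-norlabd-5-en-15-oate (both C9 epimers)
Conditions: SOCl2, pyridine, CH2Cl2, −20 to 0 °C
Reagents that add atoms: none
Why: dehydration of the tertiary alcohol through its chlorosulfite; C6 is the only carbon with β-hydrogens because C4 and C10 are quaternary, so only the C5=C6 alkene can form.

Step 11
Reactants: 16 tert-butyl 2β-(benzyloxy)-8-oxo-17-norlabd-5-en-15-oate
Product: 18 tert-butyl 2β-hydroxy-8-oxo-17-norlabdan-15-oate (5α-H; 9α-H), via unequilibrated ketone 17 (not isolated)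
Conditions: H2 (5 bar), Pd(OH)2/C, EtOAc, rt; then t-BuOK (cat.), t-BuOH, rt
Reagents that add atoms: none
Why: heterogeneous hydrogenation should add hydrogen to the α face of the C5=C6 bond, opposite the axial C10 and C4 methyl groups, which sets C5 as in a trans-decalin and cleaves the benzyl ether by hydrogenolysis; t-BuOK then equilibrates C9 through the C8 enolate to the epimer with the equatorial side chain.

Step 12
Reactants: 18 tert-butyl 2β-hydroxy-8-oxo-17-norlabdan-15-oate
Product: 19 tert-butyl 2β-hydroxylabd-8(17)-en-15-oate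
Conditions: Ph3PCH3Br, t-BuOK, toluene, 90 °C
Reagents that add atoms: methyltriphenylphosphonium bromide (C[P+](c1ccccc1)(c1ccccc1)c1ccccc1.[Br-])
Why: Wittig methylenation of the hindered C8 ketone with excess ylide; the free alcohol is present as its alkoxide and C9 stays at its thermodynamic configuration.

Step 13
Reactants: 19 tert-butyl 2β-hydroxylabd-8(17)-en-15-oate
Product: 20 tert-butyl 2β-acetoxylabd-8(17)-en-15-oate
Conditions: Ac2O, DMAP, pyridine, rt
Reagents that add atoms: acetic anhydride (CC(=O)OC(C)=O)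
Why: DMAP-catalysed acetylation of the hindered axial C2 alcohol; no stereocentre is touched.

Step 14
Reactants: 20 tert-butyl 2β-acetoxylabd-8(17)-en-15-oate
Product: 22 2β-acetoxylabd-8(17)-en-15-oic acid (target), via trimethylsilyl ester 21 (not isolated)
Conditions: TMSOTf, 2,6-lutidine, CH2Cl2, 0 °C; then H2O
Reagents that add atoms: none
Why: silyl triflate-mediated cleavage of the tert-butyl ester (loss of isobutene) under lutidine buffering should spare the acetate and the exocyclic alkene, and the silyl ester hydrolyses on aqueous work-up.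

Compound list

1 | ketoisophorone (2,6,6-trimethylcyclohex-2-ene-1,4-dione) | CC1=CC(=O)CC(C)(C)C1=O | starting material
2 | (R)-4-hydroxy-2,6,6-trimethylcyclohex-2-en-1-one | O=C1C(C)(C)C[C@@H](O)C=C1C | intermediate
3 | (R)-4-(benzyloxy)-2,6,6-trimethylcyclohex-2-en-1-one | O=C1C(C)(C)C[C@@H](OCc2ccccc2)C=C1C | intermediate
4 | lithium (S)-4-(benzyloxy)-2,6,6-trimethylcyclohex-1-en-1-olate (C10 enolate) | [Li]OC1=C(C)C[C@H](OCc2ccccc2)CC1(C)C | intermediate
5 | 2-[(1R,5R)-5-(benzyloxy)-1,3,3-trimethyl-2-oxocyclohexyl]-N-methoxy-N-methylacetamide (ring methyl cis to OBn) | O=C1C(C)(C)C[C@@H](OCc2ccccc2)C[C@]1(C)CC(=O)N(C)OC | intermediate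
6 | (S)-5-methoxy-3-methyl-5-oxopentanoic acid ((S)-methyl hydrogen 3-methylglutarate) | COC(=O)C[C@@H](C)CC(=O)O | starting material
7 | 1-tert-butyl 5-methyl (R)-3-methylpentanedioate | COC(=O)C[C@@H](C)CC(=O)OC(C)(C)C | intermediate
8 | tert-butyl (R)-5-hydroxy-3-methylpentanoate | OCC[C@@H](C)CC(=O)OC(C)(C)C | intermediate
9 | tert-butyl (S)-5-iodo-3-methylpentanoate | ICC[C@@H](C)CC(=O)OC(C)(C)C | intermediate
10 | lithium enolate of amide 5 (C9=C8 enolate) | O=C1C(C)(C)C[C@@H](OCc2ccccc2)C[C@]1(C)C=C(O[Li])N(C)OC | intermediate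
11 | tert-butyl (3R)-6-[(1R,5R)-5-(benzyloxy)-1,3,3-trimethyl-2-oxocyclohexyl]-7-[methoxy(methyl)amino]-3-methyl-7-oxoheptanoate, both epimers at C9 (heptanoate C6) | O=C1C(C)(C)C[C@@H](OCc2ccccc2)C[C@]1(C)C(CC[C@@H](C)CC(=O)OC(C)(C)C)C(=O)N(C)OC | intermediate
12 | bromomagnesium hemiaminal alkoxide (tetrahedral vinyl adduct of 11) | O=C1C(C)(C)C[C@@H](OCc2ccccc2)C[C@]1(C)C(CC[C@@H](C)CC(=O)OC(C)(C)C)C(O[Mg]Br)(C=C)N(C)OC | intermediate
13 | tert-butyl (3R)-6-[(1R,5R)-5-(benzyloxy)-1,3,3-trimethyl-2-oxocyclohexyl]-3-methyl-7-oxonon-8-enoate, both epimers at C9 (nonenoate C6) | O=C1C(C)(C)C[C@@H](OCc2ccccc2)C[C@]1(C)C(CC[C@@H](C)CC(=O)OC(C)(C)C)C(=O)C=C | intermediate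
14 | bicyclic bis(diiodosamarium) C5 alkoxide / C7=C8 enolate | I[Sm](I)OC1=CCC2(O[Sm](I)I)C(C)(C)C[C@@H](OCc3ccccc3)C[C@]2(C)C1CC[C@@H](C)CC(=O)OC(C)(C)C | intermediate
15 | tert-butyl 2β-(benzyloxy)-5-hydroxy-8-oxo-17-norlabdan-15-oate (13R; 10-methyl β; epimers at C5 and C9) | O=C1CCC2(O)C(C)(C)C[C@@H](OCc3ccccc3)C[C@]2(C)C1CC[C@@H](C)CC(=O)OC(C)(C)C | intermediate
16 | tert-butyl 2β-(benzyloxy)-8-oxo-17-norlabd-5-en-15-oate (13R; epimers at C9) | O=C1CC=C2C(C)(C)C[C@@H](OCc3ccccc3)C[C@]2(C)C1CC[C@@H](C)CC(=O)OC(C)(C)C | intermediate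
17 | tert-butyl 2β-hydroxy-8-oxo-17-norlabdan-15-oate (5α-H, trans-decalin; epimers at C9) | O=C1CC[C@H]2C(C)(C)C[C@@H](O)C[C@]2(C)C1CC[C@@H](C)CC(=O)OC(C)(C)C | intermediate
18 | tert-butyl 2β-hydroxy-8-oxo-17-norlabdan-15-oate (5α-H, 9α-H, side chain β-equatorial; 13R) | O=C1CC[C@H]2C(C)(C)C[C@@H](O)C[C@]2(C)[C@H]1CC[C@@H](C)CC(=O)OC(C)(C)C | intermediate
19 | tert-butyl 2β-hydroxylabd-8(17)-en-15-oate | C=C1CC[C@H]2C(C)(C)C[C@@H](O)C[C@]2(C)[C@H]1CC[C@@H](C)CC(=O)OC(C)(C)C | intermediate
20 | tert-butyl 2β-acetoxylabd-8(17)-en-15-oate | C=C1CC[C@H]2C(C)(C)C[C@@H](OC(C)=O)C[C@]2(C)[C@H]1CC[C@@H](C)CC(=O)OC(C)(C)C | intermediate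
21 | trimethylsilyl 2β-acetoxylabd-8(17)-en-15-oate | C=C1CC[C@H]2C(C)(C)C[C@@H](OC(C)=O)C[C@]2(C)[C@H]1CC[C@@H](C)CC(=O)O[Si](C)(C)C | intermediate
22 | 2β-acetoxylabd-8(17)-en-15-oic acid, (3R)-5-[(1S,4aS,7R,8aS)-7-acetoxy-5,5,8a-trimethyl-2-methylidenedecahydronaphthalen-1-yl]-3-methylpentanoic acid | C=C1CC[C@H]2C(C)(C)C[C@@H](OC(C)=O)C[C@]2(C)[C@H]1CC[C@@H](C)CC(=O)O | target

Total step count: 14. Longest linear sequence: 11 steps (steps 1–3 and 7–14, from ketoisophorone); the side-chain iodide 9 is made in 3 steps (4–6) and joins in step 7.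

Steps most likely to fail

1. Step 9 (key step). The enone radical anion may dimerise through C6, or be reduced to the saturated ethyl ketone, before C6 reaches the very hindered C5 carbonyl. The fallback sets out from 13 and returns at 15; it changes the ring closure to a samarium Barbier reaction of an alkyl iodide. Luche reduction (NaBH4, CeCl3, MeOH) of the enone carbonyl gives the allylic alcohol F1. TBSCl and imidazole give the silyl ether F2. Hydroboration with 9-BBN and iodinolysis of the borane (I2, NaOMe) give the primary C6 iodide F3. SmI2/HMPA then closes ring B by adding the C6 organosamarium to the C5 ketone, giving the decalinol silyl ether F4. TBAF gives the diol F5, and Dess–Martin oxidation of its secondary C8 alcohol (the tertiary C5 alcohol cannot be oxidised) gives 15.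

2. Step 3. Facial selectivity at C10 may be poor (attack syn to OBn through a twist-boat), or the borane-containing enolate may undergo O-alkylation or proton transfer. The fallback sets out from 3 and returns at 5; it sets C10 under catalyst control. The same conjugate reduction gives enolate 4, which is trapped on oxygen with allyl chloroformate as the allyl enol carbonate F6. Pd2(dba)3 with (R)-t-Bu-PHOX effects decarboxylative asymmetric allylic alkylation to the α-allyl ketone F7; this ligand enantiomer is expected to place the allyl group trans to OBn. OsO4/NaIO4 cleaves the alkene to the aldehyde F8, NaClO2 oxidation gives the acid F9, and coupling with MeNH(OMe)·HCl and EDC gives 5.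

3. Step 11. The C5=C6 bond, flanked by the quaternary C4 and C10, may resist reduction on the catalyst surface so that only debenzylation takes place, or hydrogen may add with poor facial selectivity. The fallback sets out from 16 and returns at 17. Radical hydrogen-atom-transfer hydrogenation with Mn(dpm)3 (cat.), PhSiH3 and t-BuOOH in i-PrOH reduces the hindered alkene through the tertiary C5 radical, which should take up hydrogen on the α face to give the trans-fused benzyl ether F10. H2 and Pd/C then only have to cleave the benzyl ether to give 17, which is equilibrated to 18 as in step 11.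

Further compounds

F1 | step 9 | tert-butyl (3R)-6-[(1R,5R)-5-(benzyloxy)-1,3,3-trimethyl-2-oxocyclohexyl]-7-hydroxy-3-methylnon-8-enoate (epimer mixture) | O=C1C(C)(C)C[C@@H](OCc2ccccc2)C[C@]1(C)C(CC[C@@H](C)CC(=O)OC(C)(C)C)C(O)C=C
F2 | step 9 | tert-butyldimethylsilyl ether of F1 | O=C1C(C)(C)C[C@@H](OCc2ccccc2)C[C@]1(C)C(CC[C@@H](C)CC(=O)OC(C)(C)C)C(O[Si](C)(C)C(C)(C)C)C=C
F3 | step 9 | tert-butyl (3R)-6-[(1R,5R)-5-(benzyloxy)-1,3,3-trimethyl-2-oxocyclohexyl]-7-(tert-butyldimethylsilyloxy)-9-iodo-3-methylnonanoate | O=C1C(C)(C)C[C@@H](OCc2ccccc2)C[C@]1(C)C(CC[C@@H](C)CC(=O)OC(C)(C)C)C(O[Si](C)(C)C(C)(C)C)CCI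
F4 | step 9 | tert-butyl 2β-(benzyloxy)-8-(tert-butyldimethylsilyloxy)-5-hydroxy-17-norlabdan-15-oate (epimer mixture) | CC(C)(C)[Si](C)(C)OC1CCC2(O)C(C)(C)C[C@@H](OCc3ccccc3)C[C@]2(C)C1CC[C@@H](C)CC(=O)OC(C)(C)C
F5 | step 9 | tert-butyl 2β-(benzyloxy)-5,8-dihydroxy-17-norlabdan-15-oate (epimer mixture) | OC1CCC2(O)C(C)(C)C[C@@H](OCc3ccccc3)C[C@]2(C)C1CC[C@@H](C)CC(=O)OC(C)(C)C
F6 | step 3 | allyl (S)-4-(benzyloxy)-2,6,6-trimethylcyclohex-1-en-1-yl carbonate | C=CCOC(=O)OC1=C(C)C[C@H](OCc2ccccc2)CC1(C)C
F7 | step 3 | 2-allyl-4-(benzyloxy)-2,6,6-trimethylcyclohexan-1-one (allyl trans to OBn) | O=C1C(C)(C)C[C@@H](OCc2ccccc2)C[C@]1(C)CC=C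
F8 | step 3 | 2-[5-(benzyloxy)-1,3,3-trimethyl-2-oxocyclohexyl]acetaldehyde (ring configuration as in 5) | O=C1C(C)(C)C[C@@H](OCc2ccccc2)C[C@]1(C)CC=O
F9 | step 3 | 2-[5-(benzyloxy)-1,3,3-trimethyl-2-oxocyclohexyl]acetic acid (ring configuration as in 5) | O=C1C(C)(C)C[C@@H](OCc2ccccc2)C[C@]1(C)CC(=O)O
F10 | step 11 | tert-butyl 2β-(benzyloxy)-8-oxo-17-norlabdan-15-oate (5α-H; epimers at C9) | O=C1CC[C@H]2C(C)(C)C[C@@H](OCc3ccccc3)C[C@]2(C)C1CC[C@@H](C)CC(=O)OC(C)(C)C
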